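## Retrosynthetic overview

1. Target 23 is 8α-acetoxy-9β-angeloyloxygermacra-1(10)Z,4E,11(13)-trien-12,6α-olide (germacrane numbering: ring C1–C10, lactone carbons C11–C13, C14 on C10, C15 on C4). The esters come last: angelate on O9 with retention, acetate on O8 by Mitsunobu inversion.
2. Key disconnection: the C8–C9 bond of the ten-membered ring. The enabling feature is that the two carbinol carbons C8 and C9 are adjacent and C9 is allylic to the C1=C10(CH3) alkene. The array C8(O)–C9(O)–C10=C1 is therefore the retron of a C8 aldehyde and a γ-siloxyallylchromium unit C1–C10=C9(OSiEt3), which arises by reduction of a C9 enal. Closure with allylic transposition gives the ring, C8, C9, the 1(10)Z alkene and the O8/O9 differentiation in one operation.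
3. Precursor: the monocyclic trans-α-methylene-γ-lactone dialdehyde 17. Its lactone comes from an Evans syn-aldol (C6–C7 bond, sets C6 and C7) of succinate imide 8 with 8-silyloxygeranial 5, which is made from geranyl acetate.
4. Ring order: γ-lactone first (step 6), ten-membered carbocycle second (step 12).

Key step: step 12

Remark: the stereochemical course of step 12 is predicted from a closed chair transition state and is the main assumption of the plan; it is expected to set C9 correctly and C8 as the epimer, which step 13 inverts.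

## Route

Step 1
Reactants: 1 geranyl acetate, (2E)-3,7-dimethylocta-2,6-dien-1-yl acetate
Product: 2 (2E,6E)-8-hydroxy-3,7-dimethylocta-2,6-dien-1-yl acetate
Conditions: SeO2 (cat.), t-BuOOH, salicylic acid (cat.), CH2Cl2, rt
Reagents that add atoms: tert-butyl hydroperoxide, CC(C)(C)OO; selenium dioxide (catalytic oxygen carrier), O=[Se]=O
Why: Catalytic SeO2 allylic oxidation (ene reaction, then [2,3]-sigmatropic shift) attacks the E-methyl group of the more electron-rich distal alkene, so the E-allylic alcohol should form and no stereocentre is created.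

Step 2
Reactants: 2 (2E,6E)-8-hydroxy-3,7-dimethylocta-2,6-dien-1-yl acetate
Product: 3 (2E,6E)-8-(tert-butyldimethylsilyloxy)-3,7-dimethylocta-2,6-dien-1-yl acetate
Conditions: TBSCl, imidazole, CH2Cl2, rt
Reagents that add atoms: tert-butyldimethylsilyl chloride, CC(C)(C)[Si](C)(C)Cl
Why: Imidazole-promoted silylation of a primary allylic alcohol; the acetate is untouched.

Step 3
Reactants: 3 (2E,6E)-8-(tert-butyldimethylsilyloxy)-3,7-dimethylocta-2,6-dien-1-yl acetate
Product: 4 (2E,6E)-8-(tert-butyldimethylsilyloxy)-3,7-dimethylocta-2,6-dien-1-ol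
Conditions: K2CO3 (cat.), MeOH, 0 °C to rt
Reagents that add atoms: none
Why: Base-catalysed transesterification removes the acetate while the silyl ether and both alkenes survive.

Step 4
Reactants: 4 (2E,6E)-8-(tert-butyldimethylsilyloxy)-3,7-dimethylocta-2,6-dien-1-ol
Product: 5 (2E,6E)-8-(tert-butyldimethylsilyloxy)-3,7-dimethylocta-2,6-dienal
Conditions: 2,2,6,6-tetramethylpiperidin-1-oxyl (cat.), PhI(OAc)2, CH2Cl2, rt
Reagents that add atoms: none
Why: Oxoammonium (TEMPO) oxidation of a primary allylic alcohol stops at the enal and should not isomerise the 2E alkene.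

Step 5
Reactants: 6 (S)-4-benzyloxazolidin-2-one, 7 methyl 4-chloro-4-oxobutanoate
Product: 8 methyl 4-[(S)-4-benzyl-2-oxooxazolidin-3-yl]-4-oxobutanoate
Conditions: n-BuLi, THF, −78 °C; then 7, −78 to 0 °C
Reagents that add atoms: none
Why: N-Acylation of the lithiated oxazolidinone by the acid chloride is much faster than attack at the methyl ester.

Step 6
Reactants: 8 methyl 4-[(S)-4-benzyl-2-oxooxazolidin-3-yl]-4-oxobutanoate, 5 (2E,6E)-8-(tert-butyldimethylsilyloxy)-3,7-dimethylocta-2,6-dienal
Product: 10 trans-lactone imide (S)-4-benzyl-3-{(2R,3S)-2-[(1E,5E)-7-(tert-butyldimethylsilyloxy)-2,6-dimethylhepta-1,5-dien-1-yl]-5-oxotetrahydrofuran-3-carbonyl}oxazolidin-2-one, via syn-aldol adduct 9 (not isolated)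
Conditions: Bu2BOTf, i-Pr2NEt, CH2Cl2, −78 to 0 °C; then 5, −78 to 0 °C; pH 7 buffer, MeOH, H2O2, 0 °C; then pyridinium p-toluenesulfonate (cat.), toluene, 50 °C
Reagents that add atoms: none
Why: Evans syn-aldol reaction: the Z-boron enolate of the imide (the ester is not enolised) adds 1,2 to the enal through a Zimmerman–Traxler chair whose face is fixed by the (S)-benzyl auxiliary, setting C7 (S) and C6 (R), and the γ-hydroxy ester then lactonises under mild acid to the trans-γ-lactone.

Step 7
Reactants: 10 trans-lactone imide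
Product: 11 (4R,5R)-5-[(1E,5E)-7-(tert-butyldimethylsilyloxy)-2,6-dimethylhepta-1,5-dien-1-yl]-4-(hydroxymethyl)dihydrofuran-2(3H)-one
Conditions: NaBH4, THF/H2O (4:1), 0 °C; neutral work-up
Reagents that add atoms: none
Why: Reductive cleavage of the N-acyloxazolidinone: the exocyclic imide carbonyl is far more electrophilic than the γ-lactone, so the hydride should give the primary alcohol and free the auxiliary without touching a stereocentre.

Step 8
Reactants: 11 (4R,5R)-4-(hydroxymethyl) lactone
Product: 12 (4R,5R)-4-[(tert-butyldimethylsilyloxy)methyl]-5-[(1E,5E)-7-(tert-butyldimethylsilyloxy)-2,6-dimethylhepta-1,5-dien-1-yl]dihydrofuran-2(3H)-one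
Conditions: TBSCl, imidazole, DMF, 0 °C to rt
Reagents that add atoms: tert-butyldimethylsilyl chloride, CC(C)(C)[Si](C)(C)Cl
Why: Silylation of the primary alcohol blocks translactonisation and permits the enolate chemistry of step 9.

Step 9
Reactants: 12 bis-silyl lactone
Product: 15 (4R,5R)-4-[(tert-butyldimethylsilyloxy)methyl]-5-[(1E,5E)-7-(tert-butyldimethylsilyloxy)-2,6-dimethylhepta-1,5-dien-1-yl]-3-methylidenedihydrofuran-2(3H)-one, via Mannich base 13 (not isolated), via ammonium iodide 14 (not isolated)
Conditions: LiN(i-Pr)2, THF, −78 °C; Me2N=CH2 I (Eschenmoser's salt), −78 to 0 °C; then MeI, MeOH, rt; then aq. NaHCO3, EtOAc, rt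
Reagents that add atoms: dimethylmethylideneammonium iodide, C=[N+](C)C.[I-]
Why: Mannich reaction of the lactone enolate with Eschenmoser's salt (anti to the C7 substituent), then exhaustive methylation and Hofmann-type elimination of trimethylamine, should give the α-methylene lactone; the C11 centre of 13 is lost again.

Step 10
Reactants: 15 bis-silyl α-methylene lactone
Product: 16 (4R,5R)-5-[(1E,5E)-7-hydroxy-2,6-dimethylhepta-1,5-dien-1-yl]-4-(hydroxymethyl)-3-methylidenedihydrofuran-2(3H)-one
Conditions: HF·pyridine, pyridine, THF, 0 °C to rt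
Reagents that add atoms: none
Why: Buffered fluoride cleavage of both primary silyl ethers; these weakly acidic conditions should neither add to the methylene lactone nor move the lactone to the primary oxygen.

Step 11
Reactants: 16 diol
Product: 17 (2R,3S)-2-[(1E,5E)-2,6-dimethyl-7-oxohepta-1,5-dien-1-yl]-4-methylidene-5-oxotetrahydrofuran-3-carbaldehyde
Conditions: Dess–Martin periodinane, pyridine, CH2Cl2, 0 °C; used crude at once
Reagents that add atoms: none
Why: Dess–Martin oxidation converts the allylic and the saturated primary alcohol to aldehydes under near-neutral conditions, which should avoid epimerisation at C7, β-elimination of the lactone oxygen and alkene migration.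

Step 12
Reactants: 17 dialdehyde
Product: 20 (8S,9R)-8β-hydroxy-9β-(triethylsilyloxy)germacra-1(10)Z,4E,11(13)-trien-12,6α-olide, via siloxyallylchromium species 18 (not isolated), via chromium alkoxide 19 (not isolated)
Conditions: CrCl2 (6 equiv), DMF, 0 °C; 17 and Et3SiCl (1.2 equiv) in THF added by syringe pump (final 2 mM), 0 °C to rt; buffered aqueous work-up
Reagents that add atoms: chlorotriethylsilane, CC[Si](Cl)(CC)CC
Why: Proposed new method: CrCl2 should reduce only the conjugated C9 enal once its oxygen is silylated by Et3SiCl (the saturated C8 aldehyde and the acrylate lactone are not reduced by divalent chromium), a second CrCl2 captures the γ-siloxyallyl radical as the trivalent allylchromium 18 (chromium on C1), and this adds through C9 to the C8 aldehyde in a six-membered chair with allylic transposition to C1=C10, giving alkoxide 19 and, after work-up, 20. The closest known reaction type is the CrCl2/R3SiCl cross-pinacol-type (reductive γ-siloxyallylation) coupling of enals with aldehydes, known between two molecules and for five- to seven-membered rings from 2-methylene dialdehydes, together with Nozaki–Hiyama–Kishi allylations that close ten-membered rings; new are the tether on the enal β-carbon and the ring size. The ten-membered carbocycle closes by γ-attack (SE2′) of the allyl metal so that the new alkene is endocyclic; the competing α-attack through C1 would need an eight-membered ring holding the E-4,5-alkene and is ruled out by strain. C9 is set by the E-siloxyallyl unit (from the s-trans enal, OSiEt3 equatorial) and the equatorial aldehyde substituent, which give the anti (erythro) O8/O9 pair, and C8 by Felkin–Anh addition anti to the C7–C11 bond with the tether carbon C6 gauche, so (8S,9R) is expected: C9 as in the target, C8 epimeric and corrected in step 13. The tether on C1 sits pseudo-axial (no A(1,2) strain with the C10 methyl, and on the same face of the chair as C7), which makes the 1(10)-alkene Z whatever the geometry of the starting enal. The step needs chemoselective reduction of the enal (secured by conjugation), cyclisation over oligomerisation (syringe-pump dilution) and differentiation of the two oxygens (O9 leaves silylated, O8 is freed from chromium on work-up because only a slight excess of Et3SiCl is present).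

Step 13
Reactants: 20 (8S,9R)-8β-hydroxy-9β-(triethylsilyloxy) macrocycle
Product: 21 (8R,9R)-8α-acetoxy-9β-(triethylsilyloxy)germacra-1(10)Z,4E,11(13)-trien-12,6α-olide
Conditions: PPh3, DIAD, THF, 0 °C (betaine pre-formed); then AcOH and 20, 0 °C to rt
Reagents that add atoms: acetic acid, CC(=O)O
Why: Mitsunobu esterification: acetate should displace the C8 alkoxyphosphonium ion by SN2 with inversion, turning the 8β-alcohol into the 8α-acetate, and pre-forming the betaine keeps free phosphine away from the methylene lactone.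

Step 14
Reactants: 21 8α-acetoxy-9β-(triethylsilyloxy) macrocycle
Product: 22 (8R,9R)-8α-acetoxy-9β-hydroxygermacra-1(10)Z,4E,11(13)-trien-12,6α-olide
Conditions: HF·pyridine, pyridine, THF, 0 °C
Reagents that add atoms: none
Why: Buffered fluoride desilylation frees the allylic 9-hydroxyl under conditions too mild for acetyl migration or lactone opening.

Step 15
Reactants: 22 8α-acetoxy-9β-hydroxy macrocycle
Product: 23 (6R,7S,8R,9R)-8α-acetoxy-9β-angeloyloxygermacra-1(10)Z,4E,11(13)-trien-12,6α-olide (target)
Conditions: angelic acid, 2,4,6-trichlorobenzoyl chloride, Et3N, toluene, rt; then 22, 80 °C (no nucleophilic catalyst)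
Reagents that add atoms: angelic acid, C/C=C(/C)C(=O)O
Why: Yamaguchi esterification through the mixed anhydride acylates O9 with retention at C9, and leaving out a nucleophilic catalyst should keep the Z (angelate) geometry from isomerising to the tiglate.

## Compound list

1 | geranyl acetate | CC(=O)OC/C=C(\C)CCC=C(C)C | starting material
2 | (2E,6E)-8-hydroxy-3,7-dimethylocta-2,6-dien-1-yl acetate | CC(=O)OC/C=C(\C)CC/C=C(\C)CO | intermediate
3 | (2E,6E)-8-(tert-butyldimethylsilyloxy)-3,7-dimethylocta-2,6-dien-1-yl acetate | CC(=O)OC/C=C(\C)CC/C=C(\C)CO[Si](C)(C)C(C)(C)C | intermediate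
4 | (2E,6E)-8-(tert-butyldimethylsilyloxy)-3,7-dimethylocta-2,6-dien-1-ol | OC/C=C(\C)CC/C=C(\C)CO[Si](C)(C)C(C)(C)C | intermediate
5 | (2E,6E)-8-(tert-butyldimethylsilyloxy)-3,7-dimethylocta-2,6-dienal | O=C/C=C(\C)CC/C=C(\C)CO[Si](C)(C)C(C)(C)C | intermediate
6 | (S)-4-benzyloxazolidin-2-one | O=C1N[C@@H](Cc2ccccc2)CO1 | starting material
7 | methyl 4-chloro-4-oxobutanoate | COC(=O)CCC(Cl)=O | starting material
8 | methyl 4-[(S)-4-benzyl-2-oxooxazolidin-3-yl]-4-oxobutanoate | COC(=O)CCC(=O)N1[C@@H](Cc2ccccc2)COC1=O | intermediate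
9 | syn-aldol adduct (not isolated), methyl (3S,4R,5E,9E)-3-[(S)-4-benzyl-2-oxooxazolidine-3-carbonyl]-11-(tert-butyldimethylsilyloxy)-4-hydroxy-6,10-dimethylundeca-5,9-dienoate | COC(=O)C[C@H](C(=O)N1[C@@H](Cc2ccccc2)COC1=O)[C@H](O)/C=C(\C)CC/C=C(\C)CO[Si](C)(C)C(C)(C)C | intermediate
10 | trans-lactone imide, (S)-4-benzyl-3-{(2R,3S)-2-[(1E,5E)-7-(tert-butyldimethylsilyloxy)-2,6-dimethylhepta-1,5-dien-1-yl]-5-oxotetrahydrofuran-3-carbonyl}oxazolidin-2-one | O=C1O[C@H](/C=C(\C)CC/C=C(\C)CO[Si](C)(C)C(C)(C)C)[C@@H](C(=O)N2[C@@H](Cc3ccccc3)COC2=O)C1 | intermediate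
11 | (4R,5R)-5-[(1E,5E)-7-(tert-butyldimethylsilyloxy)-2,6-dimethylhepta-1,5-dien-1-yl]-4-(hydroxymethyl)dihydrofuran-2(3H)-one | O=C1O[C@H](/C=C(\C)CC/C=C(\C)CO[Si](C)(C)C(C)(C)C)[C@@H](CO)C1 | intermediate
12 | (4R,5R)-4-[(tert-butyldimethylsilyloxy)methyl]-5-[(1E,5E)-7-(tert-butyldimethylsilyloxy)-2,6-dimethylhepta-1,5-dien-1-yl]dihydrofuran-2(3H)-one | O=C1O[C@H](/C=C(\C)CC/C=C(\C)CO[Si](C)(C)C(C)(C)C)[C@@H](CO[Si](C)(C)C(C)(C)C)C1 | intermediate
13 | Mannich base (not isolated), (3R,4R,5R)-3-[(dimethylamino)methyl] derivative of 12 | CN(C)C[C@@H]1C(=O)O[C@H](/C=C(\C)CC/C=C(\C)CO[Si](C)(C)C(C)(C)C)[C@H]1CO[Si](C)(C)C(C)(C)C | intermediate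
14 | ammonium iodide (not isolated), N-methyl quaternary salt of 13 | C[N+](C)(C)C[C@@H]1C(=O)O[C@H](/C=C(\C)CC/C=C(\C)CO[Si](C)(C)C(C)(C)C)[C@H]1CO[Si](C)(C)C(C)(C)C.[I-] | intermediate
15 | (4R,5R)-4-[(tert-butyldimethylsilyloxy)methyl]-5-[(1E,5E)-7-(tert-butyldimethylsilyloxy)-2,6-dimethylhepta-1,5-dien-1-yl]-3-methylidenedihydrofuran-2(3H)-one | C=C1C(=O)O[C@H](/C=C(\C)CC/C=C(\C)CO[Si](C)(C)C(C)(C)C)[C@H]1CO[Si](C)(C)C(C)(C)C | intermediate
16 | (4R,5R)-5-[(1E,5E)-7-hydroxy-2,6-dimethylhepta-1,5-dien-1-yl]-4-(hydroxymethyl)-3-methylidenedihydrofuran-2(3H)-one | C=C1C(=O)O[C@H](/C=C(\C)CC/C=C(\C)CO)[C@H]1CO | intermediate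
17 | (2R,3S)-2-[(1E,5E)-2,6-dimethyl-7-oxohepta-1,5-dien-1-yl]-4-methylidene-5-oxotetrahydrofuran-3-carbaldehyde | C=C1C(=O)O[C@H](/C=C(\C)CC/C=C(\C)C=O)[C@H]1C=O | intermediate
18 | siloxyallylchromium species (not isolated): trivalent chromium dichloride on C1, E-enol triethylsilyl ether at C9=C10, C8 aldehyde intact, C1 configuration not defined | C=C1C(=O)O[C@H](/C=C(\C)CCC([Cr](Cl)Cl)/C(C)=C/O[Si](CC)(CC)CC)[C@H]1C=O | intermediate
19 | chromium alkoxide (not isolated): 8-O-CrCl2 derivative of 20 | C=C1C(=O)O[C@@H]2/C=C(\C)CC/C=C(/C)[C@@H](O[Si](CC)(CC)CC)[C@@H](O[Cr](Cl)Cl)[C@@H]12 | intermediate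
20 | (8S,9R)-8β-hydroxy-9β-(triethylsilyloxy)germacra-1(10)Z,4E,11(13)-trien-12,6α-olide | C=C1C(=O)O[C@@H]2/C=C(\C)CC/C=C(/C)[C@@H](O[Si](CC)(CC)CC)[C@@H](O)[C@@H]12 | intermediate
21 | (8R,9R)-8α-acetoxy-9β-(triethylsilyloxy)germacra-1(10)Z,4E,11(13)-trien-12,6α-olide | C=C1C(=O)O[C@@H]2/C=C(\C)CC/C=C(/C)[C@@H](O[Si](CC)(CC)CC)[C@H](OC(C)=O)[C@@H]12 | intermediate
22 | (8R,9R)-8α-acetoxy-9β-hydroxygermacra-1(10)Z,4E,11(13)-trien-12,6α-olide | C=C1C(=O)O[C@@H]2/C=C(\C)CC/C=C(/C)[C@@H](O)[C@H](OC(C)=O)[C@@H]12 | intermediate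
23 | (6R,7S,8R,9R)-8α-acetoxy-9β-angeloyloxygermacra-1(10)Z,4E,11(13)-trien-12,6α-olide | C=C1C(=O)O[C@@H]2/C=C(\C)CC/C=C(/C)[C@@H](OC(=O)/C(C)=C\C)[C@H](OC(C)=O)[C@@H]12 | target

## Step count and risks

Total: 15 steps. Longest linear sequence: 14 steps (steps 1–4 and 6–15, from geranyl acetate); step 5 is a one-step branch.

**Step 12 (key step, proposed new method).** What may go wrong: intermolecular coupling to oligomers, reduction of the enal without ring closure, or poor facial selectivity at C8 in the closed transition state.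

**Step 13.** What may go wrong: the C8 carbinol is flanked by two branched carbons, so SN2 displacement may be outrun by elimination towards C7 or by phosphine addition to the methylene lactone.

**Step 11.** What may go wrong: migration of the exocyclic double bond into conjugation with the new C8 aldehyde (loss of the C7 stereocentre), or β-elimination of the lactone carboxylate during oxidation and handling. The fallback carries the methylene group masked as its dimethylamine adduct. It sets out from Mannich base 13, which is isolated instead of being quaternised. HF·pyridine should give the amino diol F1 and Dess–Martin oxidation the amino dialdehyde F2, which has no alkene next to C7. The CrCl2/Et3SiCl cyclisation of step 12 should then give the amino macrocycle F3. Methylation (MeI) to the ammonium iodide F4 and treatment with NaHCO3 unmask the methylene lactone and come back to the route at 20.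

## Further compounds

F1 | step 11 | (3R,4R,5R)-3-[(dimethylamino)methyl]-5-[(1E,5E)-7-hydroxy-2,6-dimethylhepta-1,5-dien-1-yl]-4-(hydroxymethyl)dihydrofuran-2(3H)-one | CN(C)C[C@@H]1C(=O)O[C@H](/C=C(\C)CC/C=C(\C)CO)[C@H]1CO
F2 | step 11 | (2R,3S,4R)-4-[(dimethylamino)methyl]-2-[(1E,5E)-2,6-dimethyl-7-oxohepta-1,5-dien-1-yl]-5-oxotetrahydrofuran-3-carbaldehyde | CN(C)C[C@@H]1C(=O)O[C@H](/C=C(\C)CC/C=C(\C)C=O)[C@H]1C=O
F3 | step 11 | (8S,9R,11R)-13-(dimethylamino)-8β-hydroxy-9β-(triethylsilyloxy)-11,13-dihydrogermacra-1(10)Z,4E-dien-12,6α-olide | CN(C)C[C@@H]1C(=O)O[C@@H]2/C=C(\C)CC/C=C(/C)[C@@H](O[Si](CC)(CC)CC)[C@@H](O)[C@@H]12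
F4 | step 11 | N-methyl ammonium iodide of F3 | C[N+](C)(C)C[C@@H]1C(=O)O[C@@H]2/C=C(\C)CC/C=C(/C)[C@@H](O[Si](CC)(CC)CC)[C@@H](O)[C@@H]12.[I-]
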